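**Retrosynthetic overview**
1. Feature: in central ring B, carbons B3–B4(OH)–B5 and their two CH2 arms form the core of a 1,5-diarylpentan-3-one, and B6–B1–B2 is a malonyl unit. Rings A and C are fully substituted and cannot be acylated.
2. Last disconnections: the benzyl ethers are removed by hydrogenolysis, and the B1–butyryl bond is made by Houben–Hoesch acylation at the only free aromatic CH.
3. Key disconnection: bonds B2–B3 and B5–B6 come from double C-acylation of the ketone enol ether with malonyl dichloride. After aromatization the enol oxygen remains on B4 as an aryl ether, so it carries benzyl rather than a permanent alkyl group.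
4. Ketone: two successive Horner–Wadsworth–Emmons olefinations of 1,3-bis(diethoxyphosphoryl)propan-2-one, first with the ring C aldehyde and then with the ring A aldehyde, followed by alkene-selective hydrogenation.
5. Aldehydes: both come from 2,4,6-trihydroxytoluene by formylation, methylation of the OH para to CHO, acylation of the one free carbon, and benzylation. Rings A and C are bought as arenes, and ring B is the only ring formed.

Key step: step 11

Assumption: the benzyl enol ether is drawn as its (Z)-isomer with the double bond toward the ring A arm. The regio- and E/Z isomers formed beside it lead to the same ring B, because both alpha carbons become ring carbons. The target has no stereocentre, and every alkene geometry in the intermediates is erased before the end.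

**Step 1**
Reactants: 1 2,4,6-trihydroxytoluene
Product: 3 2,4,6-trihydroxy-3-methylbenzaldehyde, via aryliminium chloride 2 (not isolated)
Conditions: POCl3 (1.1 equiv), DMF (1.2 equiv), EtOAc, 0 °C → rt; then H2O, 50 °C
Reagents that add atoms: N,N-dimethylformamide CN(C)C=O; water O
Why: Vilsmeier–Haack formylation of a phloroglucinol, in which the two free ring carbons of 1 are equivalent by symmetry, so only one monoaldehyde can form and its formyl group slows a second attack.

**Step 2**
Reactants: 3 2,4,6-trihydroxy-3-methylbenzaldehyde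
Product: 4 2,6-dihydroxy-4-methoxy-3-methylbenzaldehyde
Conditions: Me2SO4 (1.0 equiv), K2CO3 (1.0 equiv), acetone, rt → 40 °C
Reagents that add atoms: dimethyl sulfate COS(=O)(=O)OC
Why: Williamson O-methylation with one equivalent of reagent, in which the hydroxyl para to the formyl group is the most acidic and takes no part in the hydrogen bond to the carbonyl oxygen, so it is alkylated first, the same order seen in the 4-O-alkylation of phloroacylphenones.

**Step 3**
Reactants: 4 2,6-dihydroxy-4-methoxy-3-methylbenzaldehyde
Product: 5 3-acetyl-2,6-dihydroxy-4-methoxy-5-methylbenzaldehyde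
Conditions: Ac2O (3 equiv), BF3·OEt2 (4 equiv), 60 °C; then aq NaOAc, MeOH, 50 °C
Reagents that add atoms: acetic anhydride CC(=O)OC(C)=O
Why: Friedel–Crafts acylation (O-acylation and Fries migration feed the same product) at the only unsubstituted ring carbon, with the same electron demand as the BF3-promoted conversion of monoacyl- into 2,4-diacylphloroglucinols, and BF3 does not cleave the aryl methyl ether.

**Step 4**
Reactants: 4 2,6-dihydroxy-4-methoxy-3-methylbenzaldehyde
Product: 6 3-butanoyl-2,6-dihydroxy-4-methoxy-5-methylbenzaldehyde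
Conditions: (PrCO)2O (3 equiv), BF3·OEt2 (4 equiv), 60 °C; then aq NaOAc, MeOH, 50 °C
Reagents that add atoms: butyric anhydride CCCC(=O)OC(=O)CCC
Why: Friedel–Crafts acylation as in step 3, with the regiochemistry forced because a single ring carbon is free, which places the butyryl group between the methoxy group and a hydroxyl as ring C requires.

**Step 5**
Reactants: 5 3-acetyl-2,6-dihydroxy-4-methoxy-5-methylbenzaldehyde
Product: 7 3-acetyl-2,6-bis(benzyloxy)-4-methoxy-5-methylbenzaldehyde (ring A aldehyde)
Conditions: BnBr (2.5 equiv), K2CO3 (3 equiv), n-Bu4NI (0.1 equiv), DMF, 60 °C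
Reagents that add atoms: benzyl bromide BrCc1ccccc1
Why: Williamson benzylation, run in warm DMF with iodide catalysis because both phenols are hydrogen-bonded and flanked, while the weak base leaves the acetyl and formyl groups untouched.

**Step 6**
Reactants: 6 3-butanoyl-2,6-dihydroxy-4-methoxy-5-methylbenzaldehyde
Product: 8 2,6-bis(benzyloxy)-3-butanoyl-4-methoxy-5-methylbenzaldehyde (ring C aldehyde)
Conditions: BnBr (2.5 equiv), K2CO3 (3 equiv), n-Bu4NI (0.1 equiv), DMF, 60 °C
Reagents that add atoms: benzyl bromide BrCc1ccccc1
Why: Williamson benzylation as in step 5, in which O-alkylation is the only open course because every ring carbon is substituted.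

**Step 7**
Reactants: 8 ring C aldehyde; 9 tetraethyl (2-oxopropane-1,3-diyl)bis(phosphonate)
Product: 10 ring C (E)-enone ketophosphonate
Conditions: 9 (2.5 equiv), NaH (2.0 equiv), THF, 0 °C; 8 added over 2 h, 0 °C → rt
Reagents that add atoms: none
Why: Horner–Wadsworth–Emmons olefination to the (E)-enone, in which the stabilized ketophosphonate anion is too weak a base to enolize the butyryl ketone and adds only to the aldehyde, and the excess of 9 with slow addition of 8 holds the reaction at mono-olefination.

**Step 8**
Reactants: 10 ring C (E)-enone ketophosphonate; 7 ring A aldehyde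
Product: 11 (1E,4E)-1-(ring A aryl)-5-(ring C aryl)penta-1,4-dien-3-one
Conditions: NaH (1.05 equiv), THF, 0 °C; then 7 (1.0 equiv), rt → 40 °C
Reagents that add atoms: none
Why: Second (E)-selective Horner–Wadsworth–Emmons olefination, in which the remaining ketophosphonate of 10 is deprotonated by one equivalent of NaH and meets the only aldehyde present, while the hindered aryl ketones of both partners stay out.

**Step 9**
Reactants: 11 (1E,4E)-dienone
Product: 12 1-(ring A aryl)-5-(ring C aryl)pentan-3-one
Conditions: H2 (1 atm), Pd/C (10 wt%), Ph2S (0.02 equiv), EtOAc, rt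
Reagents that add atoms: none
Why: Heterogeneous hydrogenation over sulfide-poisoned Pd/C saturates the two enone C=C bonds, while the poison shuts down hydrogenolysis of the aryl benzyl ethers and reduction of the aryl ketones.

**Step 10**
Reactants: 12 1,5-diarylpentan-3-one
Product: 14 (Z)-benzyl enol ether of the 1,5-diarylpentan-3-one, via dibenzyl ketal 13 (not isolated)
Conditions: BnOSiMe3 (2.3 equiv), TMSOTf (0.05 equiv), CH2Cl2, −78 → −20 °C; then iPr2NEt (1.6 equiv), TMSOTf (1.15 equiv), −20 → 0 °C; aq NaHCO3; filtration through basic Al2O3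
Reagents that add atoms: benzyloxytrimethylsilane C[Si](C)(C)OCc1ccccc1
Why: Silyl-triflate-catalysed ketalization with an alkoxysilane takes only the unhindered dialkyl ketone (both aryl ketones are di-ortho-substituted), and stoichiometric TMSOTf with iPr2NEt then ionizes the ketal and removes an alpha proton, the standard ketal-to-enol-ether elimination, with the triflate kept just above one equivalent so that the ring A acetyl group is not silylated.

**Step 11**
Reactants: 14 (Z)-benzyl enol ether; 15 malonyl dichloride
Product: 17 des-butyryl trimer penta-O-benzyl ether (ring B: B1 H; B2 and B6 OH; B4 OBn), via keto acyl chloride 16 (not isolated)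
Conditions: 15 (1.05 equiv), Et2O–CH2Cl2 (0.02 M), −30 °C → rt, Ar sweep; aq NaHCO3
Reagents that add atoms: none
Why: The electron-rich carbon of enol ether 14 attacks one acyl chloride of 15 and a proton is lost, which forms bond B2–B3 and gives vinylogous ester 16; proton shuttling by the HCl released re-exposes an enol ether toward the second alpha carbon. That carbon attacks the remaining acyl chloride in a 6-(enolendo)-exo-trig closure (bond B5–B6, ring B), and the benzyloxycyclohexenedione so formed tautomerizes at once to the arene. The closest known reaction is the Effenberger cyclization of alkyl enol ethers with malonyl dichloride, best known from 1-alkoxycycloalkenes and bicyclo[3.3.1]nonane-2,4,9-triones, while open-chain ketone derivatives are known to divide between this C,C path and a C,O path. Since deprotonation and aromatization are faster than dealkylation of the oxocarbenium ion, the enol alkyl group should end as the aryl ether on the B4 oxygen, so it is chosen as benzyl, and any material that loses it early still reaches the target through the last two steps. The step needs C- over O-acylation in the second event and enol ether over aryl ketone: an O-alkyl group shields the oxygen far better than a silyl group, aromatization rewards only the carbon closure, rings A and C have no free carbon, and their twisted di-ortho-substituted ketones do not enolize at −30 °C. No stereocentre is formed, and because both alpha carbons are CH2 groups that both become ring carbons, every regio- and E/Z isomer of 14 gives the same 17.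

**Step 12**
Reactants: 17 des-butyryl trimer penta-O-benzyl ether
Product: 19 penta-O-benzyl agrimol F, via ketiminium chloride 18 (not isolated)
Conditions: PrCN (5 equiv), ZnCl2 (1.5 equiv), HCl (g), Et2O, 0 °C; then THF–H2O, 60 °C
Reagents that add atoms: butyronitrile CCCC#N; water O
Why: Houben–Hoesch acylation, in which the nitrile-derived electrophile attacks B1, the only unsubstituted carbon of an activated ring and one flanked by two free hydroxyls, under conditions mild enough for aryl benzyl ethers, and warm water then hydrolyses the ketimine salt to the ketone.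

**Step 13**
Reactants: 19 penta-O-benzyl agrimol F
Product: 20 agrimol F
Conditions: H2 (1 atm), Pd/C (10 wt%), EtOAc–MeOH, rt
Reagents that add atoms: none
Why: Catalytic hydrogenolysis of the five aryl benzyl ethers, in which the three aryl ketones become hydrogen-bonded vinylogous acids as the phenols are freed and resist reduction at 1 atm, and no other reducible group is present.

**Compound list**
1 | 2,4,6-trihydroxytoluene (2-methylbenzene-1,3,5-triol) | Cc1c(O)cc(O)cc1O | starting material
2 | N,N-dimethyl-1-(2,4,6-trihydroxy-3-methylphenyl)methaniminium chloride | C[N+](C)=Cc1c(O)cc(O)c(C)c1O.[Cl-] | intermediate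
3 | 2,4,6-trihydroxy-3-methylbenzaldehyde | O=Cc1c(O)cc(O)c(C)c1O | intermediate
4 | 2,6-dihydroxy-4-methoxy-3-methylbenzaldehyde | COc1cc(O)c(C=O)c(O)c1C | intermediate
5 | 3-acetyl-2,6-dihydroxy-4-methoxy-5-methylbenzaldehyde | CC(=O)c1c(O)c(C=O)c(O)c(C)c1OC | intermediate
6 | 3-butanoyl-2,6-dihydroxy-4-methoxy-5-methylbenzaldehyde | CCCC(=O)c1c(O)c(C=O)c(O)c(C)c1OC | intermediate
7 | 3-acetyl-2,6-bis(benzyloxy)-4-methoxy-5-methylbenzaldehyde (ring A aldehyde) | CC(=O)c1c(OCc2ccccc2)c(C=O)c(OCc2ccccc2)c(C)c1OC | intermediate
8 | 2,6-bis(benzyloxy)-3-butanoyl-4-methoxy-5-methylbenzaldehyde (ring C aldehyde) | CCCC(=O)c1c(OCc2ccccc2)c(C=O)c(OCc2ccccc2)c(C)c1OC | intermediate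
9 | tetraethyl (2-oxopropane-1,3-diyl)bis(phosphonate) | CCOP(=O)(OCC)CC(=O)CP(=O)(OCC)OCC | starting material
10 | diethyl {(3E)-4-[2,6-bis(benzyloxy)-3-butanoyl-4-methoxy-5-methylphenyl]-2-oxobut-3-en-1-yl}phosphonate | CCCC(=O)c1c(OCc2ccccc2)c(/C=C/C(=O)CP(=O)(OCC)OCC)c(OCc2ccccc2)c(C)c1OC | intermediate
11 | (1E,4E)-1-[3-acetyl-2,6-bis(benzyloxy)-4-methoxy-5-methylphenyl]-5-[2,6-bis(benzyloxy)-3-butanoyl-4-methoxy-5-methylphenyl]penta-1,4-dien-3-one | CCCC(=O)c1c(OCc2ccccc2)c(/C=C/C(=O)/C=C/c2c(OCc3ccccc3)c(C)c(OC)c(C(C)=O)c2OCc2ccccc2)c(OCc2ccccc2)c(C)c1OC | intermediate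
12 | 1-[3-acetyl-2,6-bis(benzyloxy)-4-methoxy-5-methylphenyl]-5-[2,6-bis(benzyloxy)-3-butanoyl-4-methoxy-5-methylphenyl]pentan-3-one | CCCC(=O)c1c(OCc2ccccc2)c(CCC(=O)CCc2c(OCc3ccccc3)c(C)c(OC)c(C(C)=O)c2OCc2ccccc2)c(OCc2ccccc2)c(C)c1OC | intermediate
13 | dibenzyl ketal of 12 (3,3-bis(benzyloxy)-1,5-diarylpentane) | CCCC(=O)c1c(OCc2ccccc2)c(CCC(OCc2ccccc2)(OCc2ccccc2)CCc2c(OCc3ccccc3)c(C)c(OC)c(C(C)=O)c2OCc2ccccc2)c(OCc2ccccc2)c(C)c1OC | intermediate
14 | (2Z)-3-(benzyloxy)-1-(ring A aryl)-5-(ring C aryl)pent-2-ene, the benzyl enol ether of 12 | C(c1ccccc1)O/C(CCc1c(OCc2ccccc2)c(C)c(OC)c(C(=O)CCC)c1OCc1ccccc1)=C\Cc1c(OCc2ccccc2)c(C)c(OC)c(C(C)=O)c1OCc1ccccc1 | intermediate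
15 | malonyl dichloride | O=C(Cl)CC(Cl)=O | starting material
16 | (4E)-5-(benzyloxy)-4-[(ring A aryl)methyl]-3-oxo-7-(ring C aryl)hept-4-enoyl chloride | O=C(Cl)CC(=O)/C(Cc1c(OCc2ccccc2)c(C)c(OC)c(C(C)=O)c1OCc1ccccc1)=C(/OCc1ccccc1)CCc1c(OCc2ccccc2)c(C)c(OC)c(C(=O)CCC)c1OCc1ccccc1 | intermediate
17 | 5-(benzyloxy)-4-[(ring A aryl)methyl]-6-[(ring C aryl)methyl]benzene-1,3-diol (des-butyryl trimer penta-O-benzyl ether) | Oc1cc(O)c(Cc2c(OCc3ccccc3)c(C)c(OC)c(C(=O)CCC)c2OCc2ccccc2)c(OCc2ccccc2)c1Cc1c(OCc2ccccc2)c(C)c(OC)c(C(C)=O)c1OCc1ccccc1 | intermediate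
18 | B1 butan-1-iminium chloride of 17 | CCCC(=[NH2+])c1c(O)c(Cc2c(OCc3ccccc3)c(C)c(OC)c(C(C)=O)c2OCc2ccccc2)c(OCc2ccccc2)c(Cc2c(OCc3ccccc3)c(C)c(OC)c(C(=O)CCC)c2OCc2ccccc2)c1O.[Cl-] | intermediate
19 | penta-O-benzyl agrimol F (four outer phenols and B4–OH as benzyl ethers) | CCCC(=O)c1c(O)c(Cc2c(OCc3ccccc3)c(C)c(OC)c(C(C)=O)c2OCc2ccccc2)c(OCc2ccccc2)c(Cc2c(OCc3ccccc3)c(C)c(OC)c(C(=O)CCC)c2OCc2ccccc2)c1O | intermediate
20 | agrimol F | CCCC(=O)c1c(O)c(Cc2c(O)c(C)c(OC)c(C(C)=O)c2O)c(O)c(Cc2c(O)c(C)c(OC)c(C(=O)CCC)c2O)c1O | target

**Step count**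
Total step count: 13.
Longest linear sequence: 11 (steps 1, 2, 4, 6, 7, 8, 9, 10, 11, 12, 13).

**Three steps most likely to fail**

1. **Step 11.** The enol benzyl group may be lost early, after which the ring closes through oxygen instead of carbon. Intermolecular acylation may also outrun ring closure. The fallback gives up building ring B and forms the B3–CH2 and B5–CH2 bonds by Friedel–Crafts benzylation of a bought ring B.
   - It sets out from 8 and 7. Each aldehyde is reduced beside its hindered ketone (NaBH4, THF–MeOH, −20 °C), giving the ring C benzylic alcohol F1 and the ring A benzylic alcohol F2.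
   - Purchased 1-(2,4,6-trihydroxyphenyl)butan-1-one F3 (3 equiv) is alkylated by F1 (Sc(OTf)3 cat., MeCN, rt) at one of its two equivalent free carbons, giving the mono-benzylated phlorobutyrophenone F4.
   - F4 is alkylated by F2 under the same conditions at its last free carbon, giving tetra-O-benzyl agrimol F F5.
   - Hydrogenolysis as in step 13 brings the fallback back to the route at 20.

2. **Step 12.** Acid may strip benzyl groups and transfer them to B1. It may also cleave the electron-rich aryl–CH2 bonds by protonation, and the crowded ketimine may hydrolyse slowly. The fallback removes all benzyl groups before the acylation.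
   - It sets out from 17, which is hydrogenolysed (H2, Pd/C, EtOAc–MeOH, rt) to the fully deprotected des-butyryl trimer F6. This compound has one unsubstituted aromatic carbon in the whole molecule.
   - Friedel–Crafts/Fries butyrylation with (PrCO)2O and BF3·OEt2 at 40 °C, as in step 4, is followed by cleavage of aryl esters with K2CO3 in MeOH. The fallback comes back to the route at 20.

3. **Step 10.** The ring A acetyl group may be silylated to an enol ether, the ketalization may stay incomplete, and the product may hydrolyse during isolation. The fallback avoids silylating agents altogether.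
   - It sets out from 12, which is converted with HC(OMe)3 and TsOH (cat.) in MeOH at rt into the dimethyl ketal F7.
   - F7 is heated with BnOH (1.2 equiv) and pyridinium tosylate (cat.) in toluene at 110 °C with continuous removal of methanol. This is alcohol exchange followed by cracking, the process that generates allyl enol ethers for ketal Claisen rearrangements. The fallback comes back to the route at 14.

**Further compounds**
F1 | step 11 | 1-[2,4-bis(benzyloxy)-3-(hydroxymethyl)-6-methoxy-5-methylphenyl]butan-1-one | CCCC(=O)c1c(OCc2ccccc2)c(CO)c(OCc2ccccc2)c(C)c1OC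
F2 | step 11 | 1-[2,4-bis(benzyloxy)-3-(hydroxymethyl)-6-methoxy-5-methylphenyl]ethan-1-one | CC(=O)c1c(OCc2ccccc2)c(CO)c(OCc2ccccc2)c(C)c1OC
F3 | step 11 | 1-(2,4,6-trihydroxyphenyl)butan-1-one (purchased) | CCCC(=O)c1c(O)cc(O)cc1O
F4 | step 11 | 1-{3-[(ring C aryl)methyl]-2,4,6-trihydroxyphenyl}butan-1-one | CCCC(=O)c1c(O)cc(O)c(Cc2c(OCc3ccccc3)c(C)c(OC)c(C(=O)CCC)c2OCc2ccccc2)c1O
F5 | step 11 | tetra-O-benzyl agrimol F (ring B phenols free) | CCCC(=O)c1c(O)c(Cc2c(OCc3ccccc3)c(C)c(OC)c(C(C)=O)c2OCc2ccccc2)c(O)c(Cc2c(OCc3ccccc3)c(C)c(OC)c(C(=O)CCC)c2OCc2ccccc2)c1O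
F6 | step 12 | des-butyryl agrimol F (all phenols free, B1 H) | Oc1cc(O)c(Cc2c(O)c(C)c(OC)c(C(=O)CCC)c2O)c(O)c1Cc1c(O)c(C)c(OC)c(C(C)=O)c1O
F7 | step 10 | dimethyl ketal of 12 | CCCC(=O)c1c(OCc2ccccc2)c(CCC(OC)(OC)CCc2c(OCc3ccccc3)c(C)c(OC)c(C(C)=O)c2OCc2ccccc2)c(OCc2ccccc2)c(C)c1OC
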